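**Retrosynthetic overview**
1. The (E)-enol ester comes from copper-mediated C–O coupling of 3-methylbut-2-enoic acid with an (E)-alkenyltrifluoroborate. That arm and the 2-oxopropyl arm are unveiled together by one ozonolysis of a C6-vinyl/C7-methallyl cycloheptenone; the CH2OH comes from a Morita–Baylis–Hillman reaction and C7 from a trans-selective enolate alkylation.
2. The cycloheptenone core comes from (5R)-4-(bromomethyl)-4-methyl-5-vinylcyclohex-2-enone by a radical one-carbon ring expansion that forms the C3–C4 bond. In the same operation the rearranged C5 radical is captured by a vinyl ketone that brings the whole side chain and makes C5 quaternary.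
3. Enabling feature: in the seven-membered ring the enone β-carbon C3 and the fully substituted C5 are bridged by one CH2 (C4). This is the pattern left by a 1,2-vinyl shift of a CH2 radical sitting on the quaternary carbon of a cyclohex-2-enone, homoallylic to its C=C bond. C5 passes through a planar radical, so its configuration in the precursor does not matter.
4. The cyclohexenone comes from prochiral 4-(bromomethyl)-4-methylcyclohexa-2,5-dienone (benzoic acid, Birch reductive methylation) by a rhodium/(R)-BINAP desymmetrising vinyl addition; the side-chain carbinol is set by oxazaborolidine reduction.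
5. Ring order: six-membered carbocycle (from the arene), then a transient cyclopropane (3-exo), then the seven-membered ring (fragmentation); no other ring is made.

Key step: step 8

Remark on the chemistry: ring locants C1–C7 are those of the cyclohept-2-en-1-one (C1 carbonyl, C2 bearing CH2OH, C5 quaternary, C6 bearing the enol ester arm, C7 bearing the 2-oxopropyl group); vinyl ketone 10 is treated as not purchasable and is made in one step.

Step 1
Reactants: 1 benzoic acid
Product: 3 1-methylcyclohexa-2,5-diene-1-carboxylic acid, via dilithium enediolate 2 (not isolated)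
Conditions: Li (3.3 equiv), NH3(l)/THF, −78 °C; MeI, −78 °C; NH4Cl; aq HCl
Reagents that add atoms: iodomethane, CI
Why: Birch reduction of the benzoate gives the 1,4-dihydro enediolate, which is C-methylated at the carboxyl-bearing carbon (Birch reductive alkylation), so the future C5 leaves the arene as a quaternary, non-stereogenic carbon.

Step 2
Reactants: 3 1-methylcyclohexa-2,5-diene-1-carboxylic acid
Product: 4 (1-methylcyclohexa-2,5-dien-1-yl)methanol
Conditions: LiAlH4, THF, 0 °C → reflux; H2O, aq NaOH
Reagents that add atoms: none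
Why: LiAlH4 reduction of a carboxylic acid to the primary alcohol, with the skipped diene inert to hydride.

Step 3
Reactants: 4 (1-methylcyclohexa-2,5-dien-1-yl)methanol
Product: 5 3-(bromomethyl)-3-methylcyclohexa-1,4-diene
Conditions: CBr4, PPh3, CH2Cl2, 0 → 40 °C
Reagents that add atoms: tetrabromomethane, BrC(Br)(Br)Br
Why: Appel bromination by SN2 attack of bromide on the alkoxyphosphonium salt at a primary carbon that has no β-hydrogen, so elimination cannot compete.

Step 4
Reactants: 5 3-(bromomethyl)-3-methylcyclohexa-1,4-diene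
Product: 6 4-(bromomethyl)-4-methylcyclohexa-2,5-dien-1-one
Conditions: CrO3, 3,5-dimethylpyrazole, CH2Cl2, −20 °C
Reagents that add atoms: chromium trioxide, O=[Cr](=O)=O
Why: chromium-mediated allylic oxidation of the doubly allylic CH2 of a 3,3-disubstituted cyclohexa-1,4-diene should give the cross-conjugated dienone, the quaternary carbon blocking aromatisation.

Step 5
Reactants: 6 4-(bromomethyl)-4-methylcyclohexa-2,5-dien-1-one; 7 potassium ethenyltrifluoroborate
Product: 8 (5R)-4-(bromomethyl)-5-ethenyl-4-methylcyclohex-2-en-1-one (both epimers at the quaternary carbon)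
Conditions: [Rh(cod)2]PF6 (3 mol %), (R)-BINAP (3.3 mol %), PhMe/H2O, 100 °C
Reagents that add atoms: none
Why: the Hayashi–Miyaura rhodium-catalysed asymmetric 1,4-addition desymmetrises the prochiral dienone, the (R)-BINAP–Rh–vinyl species being expected (by the usual cyclohexenone facial model) to select the same enantioface on either enone arm and so give the (5R) centre that becomes C6, while the configuration created at the quaternary carbon is irrelevant because step 8 erases it.

Step 6
Reactants: 9 3-hydroxy-3-methylbutan-2-one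
Product: 10 4-hydroxy-4-methylpent-1-en-3-one
Conditions: (CH2O)n, N-methylanilinium trifluoroacetate, THF, reflux
Reagents that add atoms: formaldehyde (as paraformaldehyde), C=O
Why: Mannich-type α-methylenation (condensation with formaldehyde through the iminium salt, then elimination) at the only enolisable position of the methyl ketone.

Step 7
Reactants: 10 4-hydroxy-4-methylpent-1-en-3-one
Product: 11 4-methyl-4-[(triethylsilyl)oxy]pent-1-en-3-one
Conditions: Et3SiOTf, 2,6-lutidine, CH2Cl2, −78 → 0 °C
Reagents that add atoms: triethylsilyl trifluoromethanesulfonate, CC[Si](CC)(CC)OS(=O)(=O)C(F)(F)F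
Why: silyl triflate silylation of the tertiary alcohol, so that the later borane reduction is not perturbed by a free α-hydroxyl.

Step 8
Reactants: 8 (5R)-4-(bromomethyl)-5-ethenyl-4-methylcyclohex-2-en-1-one; 11 4-methyl-4-[(triethylsilyl)oxy]pent-1-en-3-one
Product: 16 (5S,6R)-6-ethenyl-5-methyl-5-{4-methyl-3-oxo-4-[(triethylsilyl)oxy]pentyl}cyclohept-2-en-1-one, via primary alkyl radical 12 (not isolated), via bicyclo[4.1.0]heptanyl radical 13 (not isolated), via tertiary cycloheptenyl radical 14 (not isolated), via adduct α-keto radical 15 (not isolated)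
Conditions: 11 (6 equiv), Bu3SnH (1.3 equiv) + AIBN (0.2 equiv) by syringe pump (10 h), PhH, 80 °C
Reagents that add atoms: none
Why: Proposed new method: Bu3Sn• abstracts bromine from either epimer of 8 to give primary radical 12, which closes 3-exo-trig onto the enone β-carbon (this forges the C3–C4 bond) to give the α-keto cyclopropylcarbinyl radical 13; β-scission of the internal cyclopropane bond then delivers the ring-expanded tertiary radical 14 at C5, which adds to the electron-poor vinyl ketone 11 (Giese reaction), and adduct radical 15 takes hydrogen from Bu3SnH. The closest known reaction types are the Dowd–Beckwith ring expansion and the homoallyl/cyclopropylcarbinyl 1,2-vinyl shift on one side and tin-hydride radical cyclisation with intermolecular enone trapping on the other; capture of the rearranged radical to build a quaternary stereocentre is the untested part. The cyclopropane closes by 3-exo-trig attack, and the seven-membered ring is not closed directly but arises from that bicycle by fragmentation, a net one-carbon ring expansion. The only new stereocentre, C5, is set by substrate control: planar radical 14 should be attacked on the face anti to the adjacent C6 vinyl group, which puts the side chain trans and the methyl cis to it as the target requires, and because both epimers of 8 give the same radical the step is stereoconvergent. The step needs ring expansion to outrun hydrogen transfer to 12 or 13 and intermolecular addition of 12, which the polarity-matched closure onto an enone from a gem-disubstituted carbon and a low stationary Bu3SnH concentration should secure; it also needs 14 to add to 11 faster than it is reduced or suffers a 1,2-vinyl shift, which the nucleophilic tertiary radical, the excess of 11 and slow hydride addition should secure.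

Step 9
Reactants: 16 (5S,6R)-6-ethenyl-5-methyl-5-{4-methyl-3-oxo-4-[(triethylsilyl)oxy]pentyl}cyclohept-2-en-1-one
Product: 17 (5S,6R)-6-ethenyl-5-{(3S)-3-hydroxy-4-methyl-4-[(triethylsilyl)oxy]pentyl}-5-methylcyclohept-2-en-1-ol (both C1 epimers)
Conditions: (R)-1-methyl-3,3-diphenyltetrahydro-1H,3H-pyrrolo[1,2-c][1,3,2]oxazaborole ((R)-Me-CBS, 0.3 equiv), catecholborane (3 equiv), PhMe, −78 → −40 °C; MeOH, aq NaHCO3
Reagents that add atoms: none
Why: in this Corey–Bakshi–Shibata reduction the (R)-oxazaborolidine should deliver hydride to the side-chain ketone with the silyloxy-bearing tertiary carbon as the large group, giving the (S)-carbinol by reagent control, while the enone carbonyl is reduced 1,2 as well and is restored in step 10.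

Step 10
Reactants: 17 (5S,6R)-6-ethenyl-5-{(3S)-3-hydroxy-4-methyl-4-[(triethylsilyl)oxy]pentyl}-5-methylcyclohept-2-en-1-ol
Product: 18 (5S,6R)-6-ethenyl-5-{(3S)-3-hydroxy-4-methyl-4-[(triethylsilyl)oxy]pentyl}-5-methylcyclohept-2-en-1-one
Conditions: MnO2 (excess), CH2Cl2, rt
Reagents that add atoms: none
Why: MnO2 oxidises only the allylic alcohol, so both C1 epimers converge on one enone and the saturated secondary carbinol is untouched.

Step 11
Reactants: 18 (5S,6R)-6-ethenyl-5-{(3S)-3-hydroxy-4-methyl-4-[(triethylsilyl)oxy]pentyl}-5-methylcyclohept-2-en-1-one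
Product: 19 (5S,6R)-6-ethenyl-2-(hydroxymethyl)-5-{(3S)-3-hydroxy-4-methyl-4-[(triethylsilyl)oxy]pentyl}-5-methylcyclohept-2-en-1-one
Conditions: aq CH2O (37 %), imidazole, THF/H2O, rt
Reagents that add atoms: formaldehyde, C=O
Why: Morita–Baylis–Hillman reaction, in which imidazole adds to C3, the resulting enolate is hydroxymethylated at C2 by formaldehyde and the catalyst is expelled.

Step 12
Reactants: 19 (5S,6R)-6-ethenyl-2-(hydroxymethyl)-5-{(3S)-3-hydroxy-4-methyl-4-[(triethylsilyl)oxy]pentyl}-5-methylcyclohept-2-en-1-one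
Product: 20 (5S,6R)-2-{[(tert-butyldimethylsilyl)oxy]methyl}-5-{(3S)-3-[(tert-butyldimethylsilyl)oxy]-4-methyl-4-[(triethylsilyl)oxy]pentyl}-6-ethenyl-5-methylcyclohept-2-en-1-one
Conditions: t-BuMe2SiOTf (2.5 equiv), 2,6-lutidine, CH2Cl2, −78 °C
Reagents that add atoms: tert-butyldimethylsilyl trifluoromethanesulfonate, CC(C)(C)[Si](C)(C)OS(=O)(=O)C(F)(F)F
Why: silyl triflate protection of the primary and the hindered secondary hydroxyl at low temperature, so that neither is deprotonated in step 13 nor competes in the coupling of step 17.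

Step 13
Reactants: 20 (5S,6R)-2-{[(tert-butyldimethylsilyl)oxy]methyl}-5-{(3S)-3-[(tert-butyldimethylsilyl)oxy]-4-methyl-4-[(triethylsilyl)oxy]pentyl}-6-ethenyl-5-methylcyclohept-2-en-1-one; 21 3-bromo-2-methylprop-1-ene
Product: 23 (5S,6S,7S)-2-{[(tert-butyldimethylsilyl)oxy]methyl}-5-{(3S)-3-[(tert-butyldimethylsilyl)oxy]-4-methyl-4-[(triethylsilyl)oxy]pentyl}-6-ethenyl-5-methyl-7-(2-methylprop-2-en-1-yl)cyclohept-2-en-1-one, via lithium enolate 22 (not isolated)
Conditions: LiN(iPr)2 (commercial solution, 1.1 equiv), THF, −78 °C; 21, DMPU, −78 → −40 °C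
Reagents that add atoms: none
Why: kinetic α′-deprotonation gives the cross-conjugated enolate 22, which should be alkylated by the allylic bromide on the face anti to the adjacent C6 vinyl group (enolate alkylation), setting C7 trans to C6, the arrangement that is also expected to be the thermodynamically preferred one.

Step 14
Reactants: 23 (5S,6S,7S)-2-{[(tert-butyldimethylsilyl)oxy]methyl}-5-{(3S)-3-[(tert-butyldimethylsilyl)oxy]-4-methyl-4-[(triethylsilyl)oxy]pentyl}-6-ethenyl-5-methyl-7-(2-methylprop-2-en-1-yl)cyclohept-2-en-1-one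
Product: 24 (1S,2S,7S)-4-{[(tert-butyldimethylsilyl)oxy]methyl}-7-{(3S)-3-[(tert-butyldimethylsilyl)oxy]-4-methyl-4-[(triethylsilyl)oxy]pentyl}-7-methyl-3-oxo-2-(2-oxopropyl)cyclohept-4-ene-1-carbaldehyde
Conditions: O3, CH2Cl2, −78 °C (Sudan Red 7B end-point); Me2S
Reagents that add atoms: ozone, [O-][O+]=O
Why: ozonolysis with reductive work-up should cleave the two electron-rich terminal alkenes in one operation, unveiling the C6 formyl group and the 2-oxopropyl ketone, while the electron-poor enone reacts much more slowly.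

Step 15
Reactants: 24 (1S,2S,7S)-4-{[(tert-butyldimethylsilyl)oxy]methyl}-7-{(3S)-3-[(tert-butyldimethylsilyl)oxy]-4-methyl-4-[(triethylsilyl)oxy]pentyl}-7-methyl-3-oxo-2-(2-oxopropyl)cyclohept-4-ene-1-carbaldehyde; 25 2-(dichloromethyl)-4,4,5,5-tetramethyl-1,3,2-dioxaborolane
Product: 26 (5S,6S,7S)-2-{[(tert-butyldimethylsilyl)oxy]methyl}-5-{(3S)-3-[(tert-butyldimethylsilyl)oxy]-4-methyl-4-[(triethylsilyl)oxy]pentyl}-5-methyl-7-(2-oxopropyl)-6-[(E)-2-(4,4,5,5-tetramethyl-1,3,2-dioxaborolan-2-yl)ethenyl]cyclohept-2-en-1-one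
Conditions: CrCl2 (8 equiv), LiI, THF, rt
Reagents that add atoms: none
Why: in this Takai–Utimoto boryl-olefination the geminal dichromium reagent from 25 should add to the aldehyde only (ketones are inert) and eliminate to the (E)-alkenylboronate.

Step 16
Reactants: 26 (5S,6S,7S)-2-{[(tert-butyldimethylsilyl)oxy]methyl}-5-{(3S)-3-[(tert-butyldimethylsilyl)oxy]-4-methyl-4-[(triethylsilyl)oxy]pentyl}-5-methyl-7-(2-oxopropyl)-6-[(E)-2-(4,4,5,5-tetramethyl-1,3,2-dioxaborolan-2-yl)ethenyl]cyclohept-2-en-1-one
Product: 27 potassium (E)-alkenyltrifluoroborate corresponding to 26 (pinacolboryl replaced by BF3K)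
Conditions: KHF2, MeOH/H2O, rt
Reagents that add atoms: potassium hydrogen difluoride, [K+].[F-].F
Why: fluoride exchange at boron converts the pinacol boronate into the trifluoroborate salt with retention of the alkene geometry.

Step 17
Reactants: 27 potassium (E)-alkenyltrifluoroborate corresponding to 26; 28 3-methylbut-2-enoic acid
Product: 29 (E)-2-[(1S,2S,7S)-4-{[(tert-butyldimethylsilyl)oxy]methyl}-7-{(3S)-3-[(tert-butyldimethylsilyl)oxy]-4-methyl-4-[(triethylsilyl)oxy]pentyl}-7-methyl-3-oxo-2-(2-oxopropyl)cyclohept-4-en-1-yl]ethenyl 3-methylbut-2-enoate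
Conditions: 28 (3 equiv), CuBr (20 mol %), DMAP (40 mol %), 4 Å MS, O2 (1 atm), CH2Cl2, rt
Reagents that add atoms: none
Why: Chan–Lam-type copper-mediated oxidative C–O coupling of an alkenyltrifluoroborate with a carboxylic acid is stereoretentive and should therefore give the (E)-enol ester.

Step 18
Reactants: 29 (E)-enol 3-methylbut-2-enoate, tris-silyl ether
Product: 30 (E)-2-[(1S,2S,7S)-7-[(3S)-3,4-dihydroxy-4-methylpentyl]-4-(hydroxymethyl)-7-methyl-3-oxo-2-(2-oxopropyl)cyclohept-4-en-1-yl]ethenyl 3-methylbut-2-enoate (CNP0238215.2)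
Conditions: HF·pyridine, pyridine, THF, 0 °C → rt
Reagents that add atoms: none
Why: buffered fluoride cleavage of the three silyl ethers (desilylation) under conditions that should leave the enol ester and the enone intact.

**Compound list**
1 | benzoic acid | O=C(O)c1ccccc1 | starting material
2 | dilithium enediolate of 1,4-dihydrobenzoic acid | [Li+].[Li+].[O-]C([O-])=C1C=CCC=C1 | intermediate
3 | 1-methylcyclohexa-2,5-diene-1-carboxylic acid | CC1(C=CCC=C1)C(=O)O | intermediate
4 | (1-methylcyclohexa-2,5-dien-1-yl)methanol | CC1(CO)C=CCC=C1 | intermediate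
5 | 3-(bromomethyl)-3-methylcyclohexa-1,4-diene | CC1(CBr)C=CCC=C1 | intermediate
6 | 4-(bromomethyl)-4-methylcyclohexa-2,5-dien-1-one | CC1(CBr)C=CC(=O)C=C1 | intermediate
7 | potassium ethenyltrifluoroborate | [K+].C=C[B-](F)(F)F | starting material
8 | (5R)-4-(bromomethyl)-5-ethenyl-4-methylcyclohex-2-en-1-one, both epimers at C4 | C1C(=O)C=CC(C)(CBr)[C@H]1C=C | intermediate
9 | 3-hydroxy-3-methylbutan-2-one | CC(=O)C(C)(C)O | starting material
10 | 4-hydroxy-4-methylpent-1-en-3-one | C=CC(=O)C(C)(C)O | intermediate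
11 | 4-methyl-4-[(triethylsilyl)oxy]pent-1-en-3-one | C=CC(=O)C(C)(C)O[Si](CC)(CC)CC | intermediate
12 | [(6R)-6-ethenyl-1-methyl-4-oxocyclohex-2-en-1-yl]methyl radical | C1C(=O)C=CC(C)([CH2])[C@H]1C=C | intermediate
13 | (5R)-5-ethenyl-6-methyl-3-oxobicyclo[4.1.0]heptan-2-yl radical | C1C(=O)[CH]C2CC2(C)[C@H]1C=C | intermediate
14 | 2-ethenyl-1-methyl-4-oxocyclohept-5-en-1-yl radical (vinyl-bearing centre as in 8) | C1C(=O)C=CC[C](C)[C@H]1C=C | intermediate
15 | α-keto radical formed by addition of 14 to 11 | C1C(=O)C=CC[C@](C)(C[CH]C(=O)C(C)(C)O[Si](CC)(CC)CC)[C@H]1C=C | intermediate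
16 | (5S,6R)-6-ethenyl-5-methyl-5-{4-methyl-3-oxo-4-[(triethylsilyl)oxy]pentyl}cyclohept-2-en-1-one | C1C(=O)C=CC[C@](C)(CCC(=O)C(C)(C)O[Si](CC)(CC)CC)[C@H]1C=C | intermediate
17 | (5S,6R)-6-ethenyl-5-{(3S)-3-hydroxy-4-methyl-4-[(triethylsilyl)oxy]pentyl}-5-methylcyclohept-2-en-1-ol, both C1 epimers | C1C(O)C=CC[C@](C)(CC[C@H](O)C(C)(C)O[Si](CC)(CC)CC)[C@H]1C=C | intermediate
18 | (5S,6R)-6-ethenyl-5-{(3S)-3-hydroxy-4-methyl-4-[(triethylsilyl)oxy]pentyl}-5-methylcyclohept-2-en-1-one | C1C(=O)C=CC[C@](C)(CC[C@H](O)C(C)(C)O[Si](CC)(CC)CC)[C@H]1C=C | intermediate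
19 | (5S,6R)-6-ethenyl-2-(hydroxymethyl)-5-{(3S)-3-hydroxy-4-methyl-4-[(triethylsilyl)oxy]pentyl}-5-methylcyclohept-2-en-1-one | C1C(=O)C(CO)=CC[C@](C)(CC[C@H](O)C(C)(C)O[Si](CC)(CC)CC)[C@H]1C=C | intermediate
20 | bis(tert-butyldimethylsilyl) ether of 19 | C1C(=O)C(CO[Si](C)(C)C(C)(C)C)=CC[C@](C)(CC[C@H](O[Si](C)(C)C(C)(C)C)C(C)(C)O[Si](CC)(CC)CC)[C@H]1C=C | intermediate
21 | 3-bromo-2-methylprop-1-ene | CC(=C)CBr | starting material
22 | lithium C1=C7 enolate of 20 | C1=C([O-])C(CO[Si](C)(C)C(C)(C)C)=CC[C@](C)(CC[C@H](O[Si](C)(C)C(C)(C)C)C(C)(C)O[Si](CC)(CC)CC)[C@H]1C=C.[Li+] | intermediate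
23 | (5S,6S,7S)-7-(2-methylprop-2-en-1-yl) derivative of 20 | CC(=C)C[C@@H]1C(=O)C(CO[Si](C)(C)C(C)(C)C)=CC[C@](C)(CC[C@H](O[Si](C)(C)C(C)(C)C)C(C)(C)O[Si](CC)(CC)CC)[C@H]1C=C | intermediate
24 | (1S,2S,7S)-4-{[(tert-butyldimethylsilyl)oxy]methyl}-7-{(3S)-3-[(tert-butyldimethylsilyl)oxy]-4-methyl-4-[(triethylsilyl)oxy]pentyl}-7-methyl-3-oxo-2-(2-oxopropyl)cyclohept-4-ene-1-carbaldehyde | CC(=O)C[C@@H]1C(=O)C(CO[Si](C)(C)C(C)(C)C)=CC[C@](C)(CC[C@H](O[Si](C)(C)C(C)(C)C)C(C)(C)O[Si](CC)(CC)CC)[C@H]1C=O | intermediate
25 | 2-(dichloromethyl)-4,4,5,5-tetramethyl-1,3,2-dioxaborolane | ClC(Cl)B1OC(C)(C)C(C)(C)O1 | starting material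
26 | (E)-alkenyl pinacol boronate (C6 arm CH=CH–Bpin, otherwise as 24) | CC(=O)C[C@@H]1C(=O)C(CO[Si](C)(C)C(C)(C)C)=CC[C@](C)(CC[C@H](O[Si](C)(C)C(C)(C)C)C(C)(C)O[Si](CC)(CC)CC)[C@H]1/C=C/B1OC(C)(C)C(C)(C)O1 | intermediate
27 | potassium (E)-alkenyltrifluoroborate corresponding to 26 | CC(=O)C[C@@H]1C(=O)C(CO[Si](C)(C)C(C)(C)C)=CC[C@](C)(CC[C@H](O[Si](C)(C)C(C)(C)C)C(C)(C)O[Si](CC)(CC)CC)[C@H]1/C=C/[B-](F)(F)F.[K+] | intermediate
28 | 3-methylbut-2-enoic acid | CC(C)=CC(=O)O | starting material
29 | tris-silyl ether of the target (E)-enol ester | CC(=O)C[C@@H]1C(=O)C(CO[Si](C)(C)C(C)(C)C)=CC[C@](C)(CC[C@H](O[Si](C)(C)C(C)(C)C)C(C)(C)O[Si](CC)(CC)CC)[C@H]1/C=C/OC(=O)C=C(C)C | intermediate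
30 | (E)-2-[(1S,2S,7S)-7-[(3S)-3,4-dihydroxy-4-methylpentyl]-4-(hydroxymethyl)-7-methyl-3-oxo-2-(2-oxopropyl)cyclohept-4-en-1-yl]ethenyl 3-methylbut-2-enoate | CC(=O)C[C@@H]1C(=O)C(CO)=CC[C@](C)(CC[C@H](O)C(C)(C)O)[C@H]1/C=C/OC(=O)C=C(C)C | target

**Step count and risks**
Total step count: 18. Longest linear sequence: 16 (steps 1–5 and 8–18; steps 6–7 make vinyl ketone 11).

Most likely to fail:

1. Step 8. Hydrogen transfer to the primary or the bicyclic radical may outrun ring expansion. The tertiary radical may also be reduced, undergo a 1,2-vinyl shift or telomerise before it adds to 11, and its facial selectivity may be low. Fallback, each event run separately with known chemistry, setting out from 8: an organocobalt-mediated radical reaction (Co(dmgH)2(py)Cl, NaBH4, aq NaOH/MeOH, then irradiation) generates the same primary radical without a hydrogen donor. After the 1,2-vinyl-shift ring expansion the tertiary radical is captured by divalent cobalt, and dehydrocobaltation gives (6R)-6-ethenyl-5-methylidenecyclohept-2-en-1-one F1 (endocyclic alkene isomers are equally usable). Hydrogen-atom transfer to F1 with Fe(acac)3/PhSiH3 in EtOH/ethylene glycol at 60 °C regenerates the C5 tertiary radical from the 1,1-disubstituted alkene (the monosubstituted vinyl group reacts much more slowly) in the presence of 11, a reductive olefin–enone coupling. The route is rejoined at 16.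

2. Step 17. Transmetalation of the hindered alkenylborate to copper may be slow, so that protodeboronation or homocoupling takes over. Fallback, setting out from 26: oxidation of the C–B bond with NaBO3·4H2O in THF/H2O gives, through the enol, 2-[(1S,2S,7S)-4-{[(tert-butyldimethylsilyl)oxy]methyl}-7-{(3S)-3-[(tert-butyldimethylsilyl)oxy]-4-methyl-4-[(triethylsilyl)oxy]pentyl}-7-methyl-3-oxo-2-(2-oxopropyl)cyclohept-4-en-1-yl]acetaldehyde F3. Its aldehyde enolate is O-acylated with 3-methylbut-2-enoyl chloride (Et3N, DMAP, CH2Cl2), and the (E)-isomer is separated from the (Z)-isomer, which can be equilibrated with catalytic I2. The route is rejoined at 29.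

3. Step 11. Turnover may stall, through slow conjugate addition of the amine at C3 next to the neopentyl-type C4, or through reversal of the aldol step with loss of formaldehyde. Fallback, setting out from 18: α-iodination (I2, pyridine, CH2Cl2) gives (5S,6R)-6-ethenyl-5-{(3S)-3-hydroxy-4-methyl-4-[(triethylsilyl)oxy]pentyl}-2-iodo-5-methylcyclohept-2-en-1-one F2. Stille coupling with (tributylstannyl)methanol (Pd(PPh3)4, dioxane, 80 °C) installs the hydroxymethyl group, and the route is rejoined at 19.

**Further compounds**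
F1 | step 8 | (6R)-6-ethenyl-5-methylidenecyclohept-2-en-1-one | C1C(=O)C=CCC(=C)[C@H]1C=C
F2 | step 11 | (5S,6R)-6-ethenyl-5-{(3S)-3-hydroxy-4-methyl-4-[(triethylsilyl)oxy]pentyl}-2-iodo-5-methylcyclohept-2-en-1-one | C1C(=O)C(I)=CC[C@](C)(CC[C@H](O)C(C)(C)O[Si](CC)(CC)CC)[C@H]1C=C
F3 | step 17 | 2-[(1S,2S,7S)-4-{[(tert-butyldimethylsilyl)oxy]methyl}-7-{(3S)-3-[(tert-butyldimethylsilyl)oxy]-4-methyl-4-[(triethylsilyl)oxy]pentyl}-7-methyl-3-oxo-2-(2-oxopropyl)cyclohept-4-en-1-yl]acetaldehyde | CC(=O)C[C@@H]1C(=O)C(CO[Si](C)(C)C(C)(C)C)=CC[C@](C)(CC[C@H](O[Si](C)(C)C(C)(C)C)C(C)(C)O[Si](CC)(CC)CC)[C@H]1CC=O
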